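## Structural features

The target is a biflavanone in which C3 of an upper eriodictyol-type unit (rings A, C and B; hydroxyls on C5, C7, C3' and C4') is bonded to C8'' of ring A'' of a lower naringenin unit (rings A'', C'' and B''). C2 and C3 are neighbouring stereocenters in ring C with their two aryl groups cis (2R,3R), and C2'' (S) stands alone in ring C''. The C3–C8'' bond carries four ortho substituents (the C2 aryl group and C4=O on one side, O1'' and the C7'' oxygen on the other). It is hard to form, and whenever C3 is sp2 it is a biaryl axis that may rotate slowly. C3–H is alpha to the C4 ketone and benzylic to ring A'', so acid or base would epimerise the cis pair to the more stable trans isomer. Base can also open either pyranone ring by retro-oxa-Michael reaction, which would racemise C2 and C2'' and let the lower unit close again through the other ortho oxygen to the 6''-linked isomer. The seven free phenols, a catechol among them, are sensitive to oxidants. The real difficulty is to build the congested C3–C8'' bond and to set three stereocenters, two of them contiguous and in the less stable arrangement, without acid or base once they exist. The key step uses the fact that C2'' is benzylic and para to the hydroxyl of ring B''. Two-electron oxidation of that phenol makes C2'' the exocyclic carbon of a para-quinone methide, six atoms away from the oxygen on C8a'', which closes ring C'' by forming O1''–C2''.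

## Logic of the disconnections

**13 ⇒ 12.** Six aryl oxygen–benzyl bonds are cut. The free heptaphenol should appear only in the last step and under neutral conditions, because the cis C2/C3 pair and both pyranone rings do not survive acid or base. The gain is that every earlier intermediate is a lipophilic, oxidation-resistant ether with one ether type throughout. The forward step must spare the benzylic C2–O1 and C2''–O1'' bonds, both ketones and the C3 configuration.

**12 ⇒ 11.** The C2–H and C3–H bonds are removed, so ring C becomes a chromone. This deletes both contiguous stereocenters at once; because they are cis, they correspond to one syn addition of hydrogen. It also turns the C3–C8'' bond into an sp2–sp2 bond that a cross-coupling can make. The gain is a flat upper unit at the oxidation level of a commercial flavone. The forward step must be a face-selective, catalyst-controlled hydrogenation of a tetrasubstituted, diaryl-substituted double bond that leaves C2'', the ketones and the benzyl ethers alone.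

**11 ⇒ 9 (through 10).** The O1''–C2'' bond of ring C'' is cut; this is the key disconnection. C2'' is the last stereocenter, and the open form is a saturated aryl ketone at the oxidation level of a commercial dihydrochalcone, so neither a chalcone nor a base is needed to close it. The gain is the loss of a ring and of the last stereocenter: 9 has no stereocenter, only the axis. The forward step must oxidise only the phenol of ring B'', close through the one free ortho oxygen faster than 10 isomerises, and set the new center with an external chiral acid.

**9 ⇒ 7 + 4 (through 8).** The C3–C8'' carbon–carbon bond is cut. It is the only bond joining the two flavonoid skeletons, and cutting it gives two halves of similar size, each two steps from a commercial flavonoid. The gain is full convergence. The forward step must form a tetra-ortho-substituted biaryl in the presence of two free phenols. The halide is therefore placed on the chromone carbon, and the boron, made in the same flask as 8, on the electron-rich ring.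

**4 ⇒ 2 ⇒ 1.** The carbon–iodine bond at C3 and then four oxygen–benzyl bonds are cut. C3 is the one position selected by a base and not by an electrophile, so the halogen can be placed without touching rings A and B. The benzyl groups are the ones removed at the end. The gain is a commercial starting material. The forward steps must lithiate C3 without attacking the benzylic methylenes and must etherify all four hydroxyls, the chelated 5-hydroxyl included.

**7 ⇒ 6 ⇒ 5.** The carbon–iodine bond at C3' and then two oxygen–benzyl bonds are cut. The iodine marks the future C8''. The two benzyl ethers protect the future C5'' and C7'' oxygens to the end and leave only one ortho oxygen free for step 6. The gain is a commercial starting material that already has the full carbon skeleton and oxidation level of the lower unit. The forward steps must etherify only the two most acidic hydroxyls and iodinate ortho to the chelated hydroxyl, not between the two ethers or on ring B''.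

## Other disconnections considered

**Alternative 1:** The cut is the C4a–C5 bond of ring A of the upper unit, so this phloroglucinol ring is built from an open chain.
- Forward step: dioxinone A2 would be heated in methanol to release the methyl trioxo ester A3. Mg(OMe)2 would fold A3 by Claisen condensation (chain C6 onto the ester carbon) to aryl ketone A1, whose methylene carbon is the future C3. Aroylation and cyclodehydration would then complete ring C as a chromone.
- In favour: the C3–C8'' link enters as an sp3 methylene on the lower unit before it becomes congested, so no tetra-ortho-substituted cross-coupling is needed; here the alternative is better than the chosen plan. Its key step is a Mg(OMe)2-mediated polyketide folding of a known type, so on precedent it is also better.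
- Against: A1 has three free phenols that must be differentiated again. Aldol-type folding of A3 to a pyranone or a resorcylate competes with the Claisen mode. The step creates no stereocenter. The lower unit is carried as a flavone, so two pyranone double bonds, C2=C3 and C2''=C3'', must later be reduced enantioselectively.
- Comparison: the tetrasubstituted upper hydrogenation is the same problem as in the chosen plan (equal), but a second reduction is added and the chain assembly leading to A2 is long. In step economy the chosen eight-step route is clearly ahead.

**Alternative 2:** The cut removes O1–C8a and C4–C4a, so ring A of the upper unit arrives as an aryne.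
- Forward step: CsF would release aryne A7 from silyl triflate A6. The secondary hydroxyl of the syn beta-hydroxy ester A5 would add to the aryne carbon remote from the neighbouring benzyloxy group. The aryl anion formed next to that group would attack the ester and give the cis-(2R,3R)-flavanone A4.
- In favour: two bonds and a ring form in one operation, against one bond in the chosen key step (better). The regiochemistry follows the usual preference of 3-alkoxyarynes and needs no blocking group (equal to the chosen plan, where one free hydroxyl decides). C2 and C3 are set in an open-chain precursor, so the hydrogenation of a tetrasubstituted chromone is avoided (better).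
- Against: the conditions are basic. A5 has an alpha-aryl ester hydrogen and a benzylic beta-alkoxide, so epimerisation at the future C3, retro-aldol cleavage and beta-elimination compete with addition of a hindered secondary alkoxide to A7. A4 is epimerisable by the same fluoride. The enantio- and syn-selective aldol reaction needed to make A5 from a di-ortho-substituted arylacetate is not trivial. The lower unit is still a flavone, whose C2''=C3'' bond must later be reduced enantioselectively next to the base-labile cis pair.
- Comparison: the chosen step is neutral and cannot epimerise anything; the alternative can. In step count the two are comparable, the alternative somewhat longer because A5 and A6 each need several steps.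

**Alternative 3:** The cut is C2–C3 of ring C of the upper unit.
- Forward step: a chiral divalent rhodium carboxylate such as Rh2(S-PTAD)4 would decompose diazo ketone A9. The carbene at C3 would insert into a benzylic C–H bond of one of the two equivalent 3,4-bis(benzyloxy)benzyl ethers ortho to the ketone and give A8, the fully protected target with all three stereocenters.
- In favour: both upper stereocenters are made in one catalytic step. The lower unit can be carried in its final (2''S)-flavanone form from the start. The endgame is one hydrogenolysis with no reduction of a tetrasubstituted double bond; on the endgame the alternative is better than the chosen plan.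
- Against: closing a six-membered ring by C–H insertion is less favourable than the five-membered mode, and the methylene of the C7'' benzyl ether is placed exactly for a five-membered insertion. Attack of the carbene on the ortho ether oxygen, giving an oxonium ylide and then a 1,2-benzyl shift, is a further competing path. Cis selectivity and face selectivity at a carbene next to a di-ortho-substituted aryl group are uncertain. The alpha-aryl ketone that holds the C3–C8'' bond, and diazo transfer at its hindered position, must be solved first.
- Comparison: both plans rest on a demanding ring closure with little precedent (roughly equal). The carbene has several intramolecular outlets, whereas quinone methide 10 has one nucleophile within reach. The route to A9 would be considerably longer than the five steps that lead to 9.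

Key step: step 6

Assumption: the sense of induction of (R)-TRIP, which is (R)-3,3'-bis(2,4,6-triisopropylphenyl)-1,1'-binaphthyl-2,2'-diyl hydrogen phosphate, in step 6 is a working assignment; the antipodal acid is used if the opposite sense results. In step 7 the Me-DuPhos enantiomer that leads to 12 is assigned by a test reaction.

Remark: compounds 9, 10 and 11 contain the tetra-ortho-substituted C3–C8'' biaryl axis and are drawn without an axial descriptor; if rotation is slow, each is a mixture of atropisomers that converge in step 7, where C3 becomes sp3.

## Route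

Step 1
Reactants: 1 luteolin
Product: 2 5,7,3',4'-tetra-O-benzylluteolin
Conditions: BnBr (6 equiv), K2CO3, DMF, 80 °C
Reagents that add atoms: benzyl bromide, BrCc1ccccc1
Why: Williamson etherification of all four phenols; heating with excess halide also alkylates the hydrogen-bonded 5-hydroxyl, and the ethers tolerate LiN(iPr)2, the coupling and the electrolysis while staying removable by neutral hydrogenolysis.

Step 2
Reactants: 2 5,7,3',4'-tetra-O-benzylluteolin
Product: 4 3-iodo-5,7,3',4'-tetra-O-benzylluteolin, via 3-lithioflavone 3 (not isolated)
Conditions: LiN(iPr)2 (1.3 equiv), THF, −78 °C; then I2, −78 °C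
Reagents that add atoms: iodine, [I][I]
Why: Directed lithiation and iodination; C3–H, between the carbonyl group and the enol-ether carbon, is the most acidic C–H of a flavone towards LiN(iPr)2, so the halogen is placed by deprotonation and not by electrophilic substitution, which would attack the electron-rich rings A and B. The lithio species 3 is kept at −78 °C so that it does not open to the ynone phenoxide.

Step 3
Reactants: 5 phloretin
Product: 6 4',6'-di-O-benzylphloretin
Conditions: BnBr (2.05 equiv, slow addition), K2CO3 (2.2 equiv), DMF, 0 °C → rt
Reagents that add atoms: benzyl bromide, BrCc1ccccc1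
Why: Acidity-controlled Williamson etherification; with two equivalents of base and halide only the two most acidic hydroxyls should react, the one para to the carbonyl group and then the non-chelated ortho one, as in the standard 4,6-dibenzylation of phloroacetophenone. The chelated 2'-hydroxyl and the unconjugated phenol of the 4-hydroxyphenyl ring, several pKa units weaker in a dipolar aprotic solvent, should stay free, and these are the two hydroxyls that step 6 needs.

Step 4
Reactants: 6 4',6'-di-O-benzylphloretin
Product: 7 3'-iodo-4',6'-di-O-benzylphloretin
Conditions: NIS (1.0 equiv), DMF, 0 °C, dark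
Reagents that add atoms: N-iodosuccinimide, O=C1CCC(=O)N1I
Why: Electrophilic aromatic iodination; the trioxygenated ring is far more nucleophilic than the 4-alkylphenol ring, which needs acid activation to react with NIS, and attack ortho to the chelated hydroxyl (C3') is the usual outcome for 2-hydroxy-4,6-dialkoxyaryl ketones. One equivalent at 0 °C limits di-iodination.

Step 5
Reactants: 7 3'-iodo-4',6'-di-O-benzylphloretin; 4 3-iodo-5,7,3',4'-tetra-O-benzylluteolin
Product: 9 3'-(5,7,3',4'-tetra-O-benzylluteolin-3-yl)-4',6'-di-O-benzylphloretin, via pinacol boronate 8 (not isolated)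
Conditions: B2pin2, Pd(OAc)2 (5 mol%), SPhos (10 mol%), KOAc, 1,4-dioxane, 80 °C; then 4, K3PO4, H2O, 80 °C
Reagents that add atoms: none
Why: Miyaura borylation followed in the same flask by Suzuki–Miyaura coupling; the catalyst formed from Pd(OAc)2 and SPhos (zerovalent palladium in the cycle) is established for 2,6-dioxygenated arylboron reagents and for tetra-ortho-substituted biaryls, and the 3-iodochromone is an activated partner for oxidative addition. Using 8 crude avoids its protodeboronation on silica, and the two free phenols are tolerated as phenoxides under K3PO4.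

Step 6
Reactants: 9 3'-(5,7,3',4'-tetra-O-benzylluteolin-3-yl)-4',6'-di-O-benzylphloretin
Product: 11 (2S)-5,7-di-O-benzyl-8-(5,7,3',4'-tetra-O-benzylluteolin-3-yl)naringenin, via para-quinone methide 10 (not isolated)
Conditions: graphite anode, Pt cathode, undivided cell, anode potential held at the foot of the phenol wave (found by cyclic voltammetry), about 2 F/mol, Bu4NBF4 (0.1 mol/L), (R)-TRIP (10 mol%), tetrabutylammonium salt of (R)-TRIP (10 mol%), CH2Cl2, −20 °C
Reagents that add atoms: none
Why: Proposed new method: the 4-hydroxyphenyl group, hydrogen-bonded to the chiral phosphate, is oxidised at the graphite anode by two electrons with loss of the O–H and C2''–H protons to give para-quinone methide 10, while the protons are reduced to H2 at the cathode, so the cell stays neutral and the phosphate is regenerated. The closest known reaction types are the anodic and the quinone-mediated dehydrogenation of 4-alkylphenols to para-quinone methides and the chiral-phosphoric-acid-catalysed oxa-1,6-addition of hydroxyl groups to para-quinone methides formed in situ; running the two together under electrolysis is the new element. Ring C'' closes by a 6-exo-trig oxa-1,6-addition of the C8a'' hydroxyl to the exocyclic carbon of 10, which forms O1''–C2'' and restores the aromatic ring B''. The C2'' stereocenter is controlled by the acid, whose P=O and P–OH groups bridge the attacking hydroxyl and the quinone methide oxygen between the two triisopropylphenyl groups, so that one face of the methide is exposed. The oxidation must be chemoselective, and the substrate secures this: the phenol of ring B'' is the only hydroxyl that is neither chelated to nor conjugated with a carbonyl group, all other oxygens are benzyl ethers on acyl- or pyranone-bearing rings, and proton-coupled electron transfer to the phosphate lowers its potential further. Regioselectivity is secured by the benzyl ether on the C5'' oxygen, which leaves the oxygen next to C8'' as the only one able to close. The cyclisation must outrun the prototropic shift of 10 to the 4-hydroxychalcone, which the intramolecular six-membered closure, the absence of base and the low temperature favour, and passing no more than about 2 F/mol keeps the product phenol from being oxidised on to the flavone.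

Step 7
Reactants: 11 (2S)-5,7-di-O-benzyl-8-(5,7,3',4'-tetra-O-benzylluteolin-3-yl)naringenin
Product: 12 (2R,3R,2''S)-hexa-O-benzyl biflavanone (all hydroxyls of 13 benzylated except the one on ring B'')
Conditions: H2 (60 bar), [Rh(cod)2]BF4 (10 mol%), Me-DuPhos (11 mol%, the antipode that furnishes 2R,3R), CH2Cl2–CF3CH2OH, 40 °C
Reagents that add atoms: none
Why: Homogeneous asymmetric hydrogenation of the chromone C2=C3 bond with the catalyst formed from [Rh(cod)2]BF4 and the bisphosphine (monovalent rhodium); both hydrogens are delivered to one face, so C2–H and C3–H are necessarily cis, and the ligand selects the face that gives (2R,3R). The fluorinated alcohol activates the vinylogous ester by hydrogen bonding to C4=O, and the neutral conditions leave the ketones, the benzyl ethers, C2'' and the new C3–H untouched.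

Step 8
Reactants: 12 (2R,3R,2''S)-hexa-O-benzyl biflavanone
Product: 13 CNP0105436.1, the (2R,3R,2''S)-biflavanone
Conditions: H2 (1 atm), 10% Pd/C, THF–MeOH, rt
Reagents that add atoms: none
Why: Hydrogenolysis of the six aryl benzyl ethers over Pd/C; the neutral medium at room temperature should leave the epimerisable C3–H, the benzylic C–O bonds of both pyranone rings and the ketones intact if the reaction is stopped at the calculated uptake.

## Compound list

1 | luteolin | O=c1cc(-c2ccc(O)c(O)c2)oc2cc(O)cc(O)c12 | starting material
2 | 5,7,3',4'-tetra-O-benzylluteolin; 5,7-bis(benzyloxy)-2-[3,4-bis(benzyloxy)phenyl]-4H-chromen-4-one | O=c1cc(-c2ccc(OCc3ccccc3)c(OCc3ccccc3)c2)oc2cc(OCc3ccccc3)cc(OCc3ccccc3)c12 | intermediate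
3 | 3-lithio-5,7,3',4'-tetra-O-benzylluteolin | [Li]c1c(-c2ccc(OCc3ccccc3)c(OCc3ccccc3)c2)oc2cc(OCc3ccccc3)cc(OCc3ccccc3)c2c1=O | intermediate (not isolated)
4 | 3-iodo-5,7,3',4'-tetra-O-benzylluteolin; 5,7-bis(benzyloxy)-2-[3,4-bis(benzyloxy)phenyl]-3-iodo-4H-chromen-4-one | O=c1c(I)c(-c2ccc(OCc3ccccc3)c(OCc3ccccc3)c2)oc2cc(OCc3ccccc3)cc(OCc3ccccc3)c12 | intermediate
5 | phloretin | O=C(CCc1ccc(O)cc1)c1c(O)cc(O)cc1O | starting material
6 | 4',6'-di-O-benzylphloretin; 1-[2,4-bis(benzyloxy)-6-hydroxyphenyl]-3-(4-hydroxyphenyl)propan-1-one | O=C(CCc1ccc(O)cc1)c1c(O)cc(OCc2ccccc2)cc1OCc1ccccc1 | intermediate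
7 | 3'-iodo-4',6'-di-O-benzylphloretin; 1-[4,6-bis(benzyloxy)-2-hydroxy-3-iodophenyl]-3-(4-hydroxyphenyl)propan-1-one | O=C(CCc1ccc(O)cc1)c1c(O)c(I)c(OCc2ccccc2)cc1OCc1ccccc1 | intermediate
8 | pinacol boronate; 1-[4,6-bis(benzyloxy)-2-hydroxy-3-(4,4,5,5-tetramethyl-1,3,2-dioxaborolan-2-yl)phenyl]-3-(4-hydroxyphenyl)propan-1-one | O=C(CCc1ccc(O)cc1)c1c(O)c(B2OC(C)(C)C(C)(C)O2)c(OCc2ccccc2)cc1OCc1ccccc1 | intermediate (not isolated)
9 | 3-{4,6-bis(benzyloxy)-2-hydroxy-3-[3-(4-hydroxyphenyl)propanoyl]phenyl}-5,7-bis(benzyloxy)-2-[3,4-bis(benzyloxy)phenyl]-4H-chromen-4-one (axis not specified) | O=C(CCc1ccc(O)cc1)c1c(O)c(-c2c(-c3ccc(OCc4ccccc4)c(OCc4ccccc4)c3)oc3cc(OCc4ccccc4)cc(OCc4ccccc4)c3c2=O)c(OCc2ccccc2)cc1OCc1ccccc1 | intermediate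
10 | para-quinone methide of 9; the 4-hydroxyphenyl group is a 4-oxocyclohexa-2,5-dien-1-ylidene unit doubly bonded to C2'' | O=C1C=CC(=CCC(=O)c2c(O)c(-c3c(-c4ccc(OCc5ccccc5)c(OCc5ccccc5)c4)oc4cc(OCc5ccccc5)cc(OCc5ccccc5)c4c3=O)c(OCc3ccccc3)cc2OCc2ccccc2)C=C1 | intermediate (not isolated)
11 | 5,7-bis(benzyloxy)-2-[3,4-bis(benzyloxy)phenyl]-3-[(2S)-5,7-bis(benzyloxy)-2-(4-hydroxyphenyl)-4-oxochroman-8-yl]-4H-chromen-4-one (axis not specified) | O=C1C[C@@H](c2ccc(O)cc2)Oc2c1c(OCc1ccccc1)cc(OCc1ccccc1)c2-c1c(-c2ccc(OCc3ccccc3)c(OCc3ccccc3)c2)oc2cc(OCc3ccccc3)cc(OCc3ccccc3)c2c1=O | intermediate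
12 | (2R,3R)-5,7-bis(benzyloxy)-2-[3,4-bis(benzyloxy)phenyl]-3-[(2S)-5,7-bis(benzyloxy)-2-(4-hydroxyphenyl)-4-oxochroman-8-yl]chroman-4-one | O=C1C[C@@H](c2ccc(O)cc2)Oc2c1c(OCc1ccccc1)cc(OCc1ccccc1)c2[C@H]1C(=O)c2c(OCc3ccccc3)cc(OCc3ccccc3)cc2O[C@H]1c1ccc(OCc2ccccc2)c(OCc2ccccc2)c1 | intermediate
13 | (2R,3R)-2-(3,4-dihydroxyphenyl)-5,7-dihydroxy-3-[(2S)-5,7-dihydroxy-2-(4-hydroxyphenyl)-4-oxochroman-8-yl]chroman-4-one (CNP0105436.1) | O=C1C[C@@H](c2ccc(O)cc2)Oc2c1c(O)cc(O)c2[C@H]1C(=O)c2c(O)cc(O)cc2O[C@H]1c1ccc(O)c(O)c1 | target

## Step count and least certain steps

Total: 8 steps. Longest linear sequence: 6 steps (5 → 6 → 7 → 9 → 11 → 12 → 13; the branch from 1 through 2 and 4 is equally long).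

**Step 6 (key step, proposed new method).** What is most likely to go wrong is loss of control over how the quinone methide reacts:
- ring closure in the diffusion layer before the acid is bound, which gives a racemic background;
- prototropic isomerisation to the chalcone;
- electron transfer from the benzyloxyarenes instead of the phenol;
- further oxidation of the product phenol;
- a different response of the two atropisomers of 9 to the acid.

The fallback uses known chemistry. It sets out from 9: stoichiometric 2,3-dichloro-5,6-dicyano-1,4-benzoquinone (1 equiv, 1,4-dioxane, rt), the known quinone dehydrogenation of 4-alkylphenols with trapping by an internal hydroxyl, should give the flavanone as a mixture of C2'' epimers F1. Preparative HPLC on a polysaccharide chiral phase then separates the (2''S) material from the (2''R) isomer F2. The fallback returns to the route at 11.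

**Step 7.** The most likely failures are slow or absent hydrogen uptake, because both faces of C3 are screened by O1'' and the C7'' benzyloxy group of the perpendicular ring A'', and erosion of facial selectivity where the fixed axis and the ligand are mismatched. The fallback gives up reagent control and uses C2'' as an internal reference. It sets out from 11: hydrogenation with the achiral complex [Ir(cod)(PCy3)(py)]PF6 (H2, CH2Cl2), a catalyst type established for hindered tetrasubstituted alkenes, should give by syn addition both cis products, 12 and its (2S,3S,2''S) diastereomer F3. These are separated by preparative HPLC as diastereomers, and the fallback returns to the route at 12.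

**Step 5.** The most likely failure is protodeboronation of the di-ortho-oxygenated boronate, or hydrodeiodination during its formation, outrunning transmetalation onto the hindered oxidative-addition complex of 4. The fallback reverses the polarity and changes the organometallic partner:
- 7 is converted into its bis(methoxymethyl) ether F4 (NaH, MOMCl, DMF, 0 °C).
- 2 is lithiated as in step 2 to 3 and transmetalated with ZnCl2 to the 3-(chlorozincio)flavone F5.
- Negishi coupling of F5 with F4 (Pd2(dba)3, RuPhos, THF, 65 °C), a known route to tetra-ortho-substituted biaryls, should give the bis(methoxymethyl) biaryl F6.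
- HCl in MeOH–THF at 50 °C removes both acetals, and the fallback returns to the route at 9.

**Step 3.** The most likely failure is incomplete site selectivity, with alkylation spreading to the hydroxyl of the 4-hydroxyphenyl ring or stopping at the mono-ether. The fallback masks that phenol first and sets out from 5:
- Full deprotonation of the three non-chelated hydroxyls (NaH, 3 equiv, DMF, 0 °C) and one equivalent of iPr3SiCl should silylate the most basic and least hindered oxyanion and give 4-O-(triisopropylsilyl)phloretin F7.
- BnBr (2 equiv) and K2CO3 in DMF then give the 4',6'-dibenzyl ether F8.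
- Bu4NF buffered with AcOH in THF removes the silyl group, and the fallback returns to the route at 6.

## Further compounds

F1 | step 6 | 5,7-bis(benzyloxy)-2-[3,4-bis(benzyloxy)phenyl]-3-[5,7-bis(benzyloxy)-2-(4-hydroxyphenyl)-4-oxochroman-8-yl]-4H-chromen-4-one, mixture of C2'' epimers | O=C1CC(c2ccc(O)cc2)Oc2c1c(OCc1ccccc1)cc(OCc1ccccc1)c2-c1c(-c2ccc(OCc3ccccc3)c(OCc3ccccc3)c2)oc2cc(OCc3ccccc3)cc(OCc3ccccc3)c2c1=O
F2 | step 6 | (2''R) isomer of 11 | O=C1C[C@H](c2ccc(O)cc2)Oc2c1c(OCc1ccccc1)cc(OCc1ccccc1)c2-c1c(-c2ccc(OCc3ccccc3)c(OCc3ccccc3)c2)oc2cc(OCc3ccccc3)cc(OCc3ccccc3)c2c1=O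
F3 | step 7 | (2S,3S,2''S) diastereomer of 12 | O=C1C[C@@H](c2ccc(O)cc2)Oc2c1c(OCc1ccccc1)cc(OCc1ccccc1)c2[C@@H]1C(=O)c2c(OCc3ccccc3)cc(OCc3ccccc3)cc2O[C@@H]1c1ccc(OCc2ccccc2)c(OCc2ccccc2)c1
F4 | step 5 | 1-[4,6-bis(benzyloxy)-3-iodo-2-(methoxymethoxy)phenyl]-3-[4-(methoxymethoxy)phenyl]propan-1-one | O=C(CCc1ccc(OCOC)cc1)c1c(OCOC)c(I)c(OCc2ccccc2)cc1OCc1ccccc1
F5 | step 5 | 3-(chlorozincio)-5,7,3',4'-tetra-O-benzylluteolin | Cl[Zn]c1c(-c2ccc(OCc3ccccc3)c(OCc3ccccc3)c2)oc2cc(OCc3ccccc3)cc(OCc3ccccc3)c2c1=O
F6 | step 5 | bis(methoxymethyl) ether of 9 (on the 2'-oxygen and on the oxygen of the 4-hydroxyphenyl ring) | O=C(CCc1ccc(OCOC)cc1)c1c(OCOC)c(-c2c(-c3ccc(OCc4ccccc4)c(OCc4ccccc4)c3)oc3cc(OCc4ccccc4)cc(OCc4ccccc4)c3c2=O)c(OCc2ccccc2)cc1OCc1ccccc1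
F7 | step 3 | 4-O-(triisopropylsilyl)phloretin; 1-(2,4,6-trihydroxyphenyl)-3-[4-(triisopropylsilyloxy)phenyl]propan-1-one | O=C(CCc1ccc(O[Si](C(C)C)(C(C)C)C(C)C)cc1)c1c(O)cc(O)cc1O
F8 | step 3 | 4',6'-di-O-benzyl-4-O-(triisopropylsilyl)phloretin | O=C(CCc1ccc(O[Si](C(C)C)(C(C)C)C(C)C)cc1)c1c(O)cc(OCc2ccccc2)cc1OCc1ccccc1
A1 | alternative 1 | 2-[5,7-bis(benzyloxy)-2-(4-benzyloxyphenyl)-4-oxo-4H-chromen-8-yl]-1-(2,4,6-trihydroxyphenyl)ethanone | O=C(Cc1c(OCc2ccccc2)cc(OCc2ccccc2)c2c(=O)cc(-c3ccc(OCc4ccccc4)cc3)oc12)c1c(O)cc(O)cc1O
A2 | alternative 1 | 6-{5-[5,7-bis(benzyloxy)-2-(4-benzyloxyphenyl)-4-oxo-4H-chromen-8-yl]-2,4-dioxopentyl}-2,2-dimethyl-4H-1,3-dioxin-4-one | CC1(C)OC(=O)C=C(CC(=O)CC(=O)Cc2c(OCc3ccccc3)cc(OCc3ccccc3)c3c(=O)cc(-c4ccc(OCc5ccccc5)cc4)oc23)O1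
A3 | alternative 1 | methyl 8-[5,7-bis(benzyloxy)-2-(4-benzyloxyphenyl)-4-oxo-4H-chromen-8-yl]-3,5,7-trioxooctanoate | COC(=O)CC(=O)CC(=O)CC(=O)Cc1c(OCc2ccccc2)cc(OCc2ccccc2)c2c(=O)cc(-c3ccc(OCc4ccccc4)cc3)oc12
A4 | alternative 2 | (2R,3R)-5,7-bis(benzyloxy)-2-[3,4-bis(benzyloxy)phenyl]-3-[5,7-bis(benzyloxy)-2-(4-benzyloxyphenyl)-4-oxo-4H-chromen-8-yl]chroman-4-one | O=c1cc(-c2ccc(OCc3ccccc3)cc2)oc2c1c(OCc1ccccc1)cc(OCc1ccccc1)c2[C@H]1C(=O)c2c(OCc3ccccc3)cc(OCc3ccccc3)cc2O[C@H]1c1ccc(OCc2ccccc2)c(OCc2ccccc2)c1
A5 | alternative 2 | methyl (2R,3R)-3-[3,4-bis(benzyloxy)phenyl]-2-[5,7-bis(benzyloxy)-2-(4-benzyloxyphenyl)-4-oxo-4H-chromen-8-yl]-3-hydroxypropanoate | O=c1cc(-c2ccc(OCc3ccccc3)cc2)oc2c1c(OCc1ccccc1)cc(OCc1ccccc1)c2[C@@H](C(=O)OC)[C@@H](O)c1ccc(OCc2ccccc2)c(OCc2ccccc2)c1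
A6 | alternative 2 | 3,5-bis(benzyloxy)-2-(trimethylsilyl)phenyl trifluoromethanesulfonate | C[Si](C)(C)c1c(OCc2ccccc2)cc(OCc2ccccc2)cc1OS(=O)(=O)C(F)(F)F
A7 | alternative 2 | 3,5-bis(benzyloxy)benzyne | C1(OCc2ccccc2)=CC(OCc2ccccc2)=CC#C1
A8 | alternative 3 | (2R,3R)-7-(benzyloxy)-5-[3,4-bis(benzyloxy)benzyloxy]-2-[3,4-bis(benzyloxy)phenyl]-3-[(2S)-5,7-bis(benzyloxy)-2-(4-benzyloxyphenyl)-4-oxochroman-8-yl]chroman-4-one | O=C1C[C@@H](c2ccc(OCc3ccccc3)cc2)Oc2c1c(OCc1ccccc1)cc(OCc1ccccc1)c2[C@H]1C(=O)c2c(OCc3ccc(OCc4ccccc4)c(OCc4ccccc4)c3)cc(OCc3ccccc3)cc2O[C@H]1c1ccc(OCc2ccccc2)c(OCc2ccccc2)c1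
A9 | alternative 3 | (2S)-5,7-bis(benzyloxy)-2-(4-benzyloxyphenyl)-8-(1-diazo-2-{4-(benzyloxy)-2,6-bis[3,4-bis(benzyloxy)benzyloxy]phenyl}-2-oxoethyl)chroman-4-one | O=C1C[C@@H](c2ccc(OCc3ccccc3)cc2)Oc2c1c(OCc1ccccc1)cc(OCc1ccccc1)c2C(=[N+]=[N-])C(=O)c1c(OCc2ccc(OCc3ccccc3)c(OCc3ccccc3)c2)cc(OCc2ccccc2)cc1OCc1ccc(OCc2ccccc2)c(OCc2ccccc2)c1
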